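**Plan**

1. Cuts: ring C (the pyranone) at O1–C2 and at C3–C4, back to an epoxy ketone whose aroyl group shifts, and from there to a chalcone (aldol bond). Ring D (the dimethylpyran) is cut at the bond between C3' of ring B and the vinylic CH, back to an aryl 1,1-dimethylpropargyl ether.
2. Enabling feature: the ring D oxygen sits on C4' next to the free position C3', so O–C4'=C3' and the chain O–C(CH3)2–C≡CH form the six-atom array of a [3,3] shift. The 2'-oxygen on the other side of C3', kept as a free OH hydrogen-bonded to a formyl group on C1', fixes the C3'=C4' bond and steers the shift to C3' and not to C5'.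
3. Forward order: ring B aldehyde, propargyl ether, ring D by a sigmatropic/electrocyclic cascade, O-methylation, chalcone with the ring A ketone, epoxide, then aroyl shift and closure of ring C last. The formyl carbon that steered the cascade ends as C3 and the acetyl methyl carbon as C2.
4. The chalcone is converted by nucleophilic epoxidation and Lewis acid rearrangement. Tl(NO3)3 and hypervalent iodine reagents are avoided because the electron-rich ring D olefin should not survive their electrophilic attack.
5. Stereochemistry: the target is achiral. The racemic trans-epoxide is the only stereodefined intermediate and both its centres are erased in the last step.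

Key step: step 2

Assumption: compounds 1, 2 and 9 are taken as commercial. Ring D is numbered as a 2H-chromene (O1, C2, C3, C4, C4a, C5–C8, C8a), so that chromene C6 is C1' of ring B and chromene C5 is C2'.

**Route**

Step 1
Reactants: 1 2,4-dihydroxybenzaldehyde; 2 3-chloro-3-methylbut-1-yne
Product: 3 2-hydroxy-4-[(2-methylbut-3-yn-2-yl)oxy]benzaldehyde
Conditions: K2CO3, KI, CuI (cat.), acetone, 60 °C, N2
Reagents that add atoms: none
Why: Williamson-type O-alkylation in which the 4-OH, acidified by the para formyl group and not engaged in the hydrogen bond, is alkylated selectively by the copper-activated tertiary propargylic chloride while the chelated 2-OH stays free.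

Step 2
Reactants: 3 2-hydroxy-4-[(2-methylbut-3-yn-2-yl)oxy]benzaldehyde
Product: 7 5-hydroxy-2,2-dimethyl-2H-chromene-6-carbaldehyde, via allenyl dienone 4 (not isolated), via allenylphenol 5 (not isolated), via ortho-quinone methide 6 (not isolated)
Conditions: PhNEt2, 185 °C, N2
Reagents that add atoms: none
Why: An aromatic propargyl Claisen rearrangement ([3,3]-sigmatropic shift through a six-centre transition state) joins ring carbon C3 to the terminal alkyne carbon and gives allenyl dienone 4, which enolises to allenylphenol 5; a [1,5]-hydrogen shift from the new phenol OH to the central allene carbon gives the (Z)-ortho-quinone methide 6, and its thermal disrotatory oxa-6π electrocyclisation re-forms the O–C(CH3)2 bond. The closest known reaction type is the thermal conversion of aryl 1,1-dimethylpropargyl ethers into 2,2-dimethyl-2H-chromenes. The pyran ring is closed in two pericyclic events, the aryl–CH bond in the [3,3] shift and the six-membered ring itself by 6π closure of the oxatriene O=C4–C3=CH–CH=C(CH3)2. No stereocentre persists, because the sp3 centre of 4 is lost on enolisation and the product is achiral. The selectivity needed is C3 against C5 as migration terminus: the hydrogen bond between the 2-OH and the formyl oxygen forms a six-membered chelate that localises the C1=C2 and hence the C3=C4 bond of the benzene ring, so only the O–C4=C3 unit has the enol ether character the shift needs. The geminal methyl groups lower the temperature of the shift and make the final ring closure irreversible.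

Step 3
Reactants: 7 5-hydroxy-2,2-dimethyl-2H-chromene-6-carbaldehyde
Product: 8 5-methoxy-2,2-dimethyl-2H-chromene-6-carbaldehyde
Conditions: MeI, K2CO3, DMF, 40 °C
Reagents that add atoms: iodomethane, CI
Why: SN2 O-methylation of the phenoxide (Williamson ether synthesis), for which the chelated 5-OH needs the polar solvent and gentle heating while no other nucleophilic site is present.

Step 4
Reactants: 9 1-(2-hydroxy-4-methoxyphenyl)ethanone (paeonol)
Product: 10 1-[4-methoxy-2-(methoxymethoxy)phenyl]ethanone
Conditions: MOMCl, K2CO3, acetone, reflux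
Reagents that add atoms: chloromethyl methyl ether, COCCl
Why: Williamson-type protection of the chelated 2-OH as its methoxymethyl ether, which should survive the basic aldol and epoxidation steps and prevent ring closure of the phenol onto the enone or the epoxide before the rearrangement.

Step 5
Reactants: 8 5-methoxy-2,2-dimethyl-2H-chromene-6-carbaldehyde; 10 1-[4-methoxy-2-(methoxymethoxy)phenyl]ethanone
Product: 11 (2E)-1-[4-methoxy-2-(methoxymethoxy)phenyl]-3-(5-methoxy-2,2-dimethyl-2H-chromen-6-yl)prop-2-en-1-one
Conditions: KOH, EtOH/H2O, rt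
Reagents that add atoms: none
Why: Claisen–Schmidt (crossed aldol) condensation in which only the methyl ketone is enolisable, the aldehyde cannot self-condense, and E1cB dehydration gives the conjugated (E)-enone.

Step 6
Reactants: 11 (2E)-1-[4-methoxy-2-(methoxymethoxy)phenyl]-3-(5-methoxy-2,2-dimethyl-2H-chromen-6-yl)prop-2-en-1-one
Product: 12 trans-[3-(5-methoxy-2,2-dimethyl-2H-chromen-6-yl)oxiran-2-yl][4-methoxy-2-(methoxymethoxy)phenyl]methanone (racemic)
Conditions: 30% H2O2, NaOH (aq, substoichiometric), MeOH/THF, 0 °C to rt
Reagents that add atoms: hydrogen peroxide, OO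
Why: Weitz–Scheffer nucleophilic epoxidation in which hydroperoxide anion adds in conjugate fashion only to the electron-poor enone and leaves the electron-rich ring D olefin untouched, and closure of the enolate gives the trans-epoxide as a racemate whose centres are erased in step 7.

Step 7
Reactants: 12 trans-[3-(5-methoxy-2,2-dimethyl-2H-chromen-6-yl)oxiran-2-yl][4-methoxy-2-(methoxymethoxy)phenyl]methanone
Product: 16 7-methoxy-3-(5-methoxy-2,2-dimethyl-2H-chromen-6-yl)-4H-chromen-4-one, via formyl ketone 13 (not isolated), via free phenol 14 (not isolated), via lactol 15 (not isolated)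
Conditions: BF3·OEt2 (0.5 equiv), CH2Cl2, 0 °C; then 3 M HCl, MeOH, 50 °C
Reagents that add atoms: none
Why: Meinwald-type rearrangement of a chalcone epoxide (the epoxide route to isoflavones), in which BF3 opens the epoxide at the benzylic carbon, whose cation is stabilised by the ortho and para oxygens of ring B, the aroyl group shifts to that carbon to give formyl ketone 13, and acid then removes the MOM group so that phenol 14 closes onto the aldehyde to lactol 15, which loses water to the chromen-4-one.

**Compound list**

1 | 2,4-dihydroxybenzaldehyde | O=Cc1ccc(O)cc1O | starting material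
2 | 3-chloro-3-methylbut-1-yne | C#CC(C)(C)Cl | starting material
3 | 2-hydroxy-4-[(2-methylbut-3-yn-2-yl)oxy]benzaldehyde | C#CC(C)(C)Oc1ccc(C=O)c(O)c1 | intermediate
4 | 2-hydroxy-3-(3-methylbuta-1,2-dien-1-yl)-4-oxocyclohexa-1,5-diene-1-carbaldehyde (racemic) | O=CC1=C(O)C(C=C=C(C)C)C(=O)C=C1 | intermediate (not isolated)
5 | 2,4-dihydroxy-3-(3-methylbuta-1,2-dien-1-yl)benzaldehyde | O=Cc1ccc(O)c(C=C=C(C)C)c1O | intermediate (not isolated)
6 | (3Z)-2-hydroxy-3-(3-methylbut-2-en-1-ylidene)-4-oxocyclohexa-1,5-diene-1-carbaldehyde | O=CC1=C(O)/C(=C/C=C(C)C)C(=O)C=C1 | intermediate (not isolated)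
7 | 5-hydroxy-2,2-dimethyl-2H-chromene-6-carbaldehyde | CC1(C)C=Cc2c(O1)ccc(C=O)c2O | intermediate
8 | 5-methoxy-2,2-dimethyl-2H-chromene-6-carbaldehyde | COc1c(C=O)ccc2OC(C)(C)C=Cc12 | intermediate
9 | 1-(2-hydroxy-4-methoxyphenyl)ethanone (paeonol) | CC(=O)c1ccc(OC)cc1O | starting material
10 | 1-[4-methoxy-2-(methoxymethoxy)phenyl]ethanone | COCOc1cc(OC)ccc1C(C)=O | intermediate
11 | (2E)-1-[4-methoxy-2-(methoxymethoxy)phenyl]-3-(5-methoxy-2,2-dimethyl-2H-chromen-6-yl)prop-2-en-1-one | COCOc1cc(OC)ccc1C(=O)/C=C/c1ccc2OC(C)(C)C=Cc2c1OC | intermediate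
12 | trans-[3-(5-methoxy-2,2-dimethyl-2H-chromen-6-yl)oxiran-2-yl][4-methoxy-2-(methoxymethoxy)phenyl]methanone (racemic, one enantiomer drawn) | COCOc1cc(OC)ccc1C(=O)[C@H]1O[C@@H]1c1ccc2OC(C)(C)C=Cc2c1OC | intermediate
13 | 2-(5-methoxy-2,2-dimethyl-2H-chromen-6-yl)-3-[4-methoxy-2-(methoxymethoxy)phenyl]-3-oxopropanal (racemic) | COCOc1cc(OC)ccc1C(=O)C(C=O)c1ccc2OC(C)(C)C=Cc2c1OC | intermediate (not isolated)
14 | 3-(2-hydroxy-4-methoxyphenyl)-2-(5-methoxy-2,2-dimethyl-2H-chromen-6-yl)-3-oxopropanal (racemic) | COc1ccc(C(=O)C(C=O)c2ccc3OC(C)(C)C=Cc3c2OC)c(O)c1 | intermediate (not isolated)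
15 | 2-hydroxy-7-methoxy-3-(5-methoxy-2,2-dimethyl-2H-chromen-6-yl)-2,3-dihydro-4H-chromen-4-one (racemic mixture of diastereomers) | COc1ccc2C(=O)C(c3ccc4OC(C)(C)C=Cc4c3OC)C(O)Oc2c1 | intermediate (not isolated)
16 | 7-methoxy-3-(5-methoxy-2,2-dimethyl-2H-chromen-6-yl)-4H-chromen-4-one | COc1ccc2c(=O)c(-c3ccc4c(c3OC)C=CC(C)(C)O4)coc2c1 | target

**Step count**

Total: 7 steps. Longest linear sequence: 6 steps (steps 1, 2, 3, 5, 6, 7); step 4 is the side branch.

**Steps most likely to fail**

Step 7. The benzylic cation may be diverted before the aroyl group migrates: hydride shift to a 1,2-diketone, capture by the MOM oxygen, or ring closure of a prematurely freed phenol at the benzylic carbon. The Lewis acid may also oligomerise the ring D olefin, or methanol may add across it in the acid stage. The fallback builds ring C from a deoxybenzoin and a one-carbon unit, without cation or Lewis acid, setting out from 8 and returning at 16. Condensation of 8 with 4-methylbenzenesulfonohydrazide (MeOH, rt) should give tosylhydrazone F1. Heating F1 with K2CO3 in 1,4-dioxane at 110 °C releases aryldiazomethane F2 in the flask. F2 inserts into the formyl C–H bond of 4-methoxy-2-(methoxymethoxy)benzaldehyde F3, itself made from commercial 2-hydroxy-4-methoxybenzaldehyde with MOMCl and K2CO3 in acetone, to give deoxybenzoin F4. Dilute HCl in MeOH frees phenol F5. N,N-Dimethylformamide dimethyl acetal in toluene at 90 °C then gives enaminone F6, which closes to 16 with loss of dimethylamine.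

Step 6. Conjugate addition of hydroperoxide may be slow because the donor-substituted ring B deactivates the enone, retro-aldol cleavage may compete under base, and the acid-labile benzylic epoxide may open during isolation. The fallback is a Darzens condensation that needs neither enone nor peroxide, setting out from 8 and 10 and returning at 12 (steps 5 and 6 are both bypassed). Ketone 10 would be converted with LiN(SiMe3)2 and Me3SiCl (THF, −78 °C) into silyl enol ether F7 and brominated in the same flask with N-bromosuccinimide at 0 °C to bromo ketone F8. Condensation of F8 with 8 (NaOMe, MeOH, 0 °C to rt) should give the trans-epoxy ketone 12 directly.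

Step 2. The aldehyde may degrade at the temperature of the sigmatropic shift, the shift may leak to C5 if the basic solvent breaks the hydrogen bond, and the ortho-quinone methide may dimerise before it cyclises. The fallback forms the same aryl–CH bond by an aldol-type C-alkylation at room temperature, setting out from 1 and returning at 7 (steps 1 and 2 are both bypassed). Compound 1 and 3-methylbut-2-enal with Ca(OH)2 in MeOH at rt (or in pyridine at 140 °C) should give benzylic alcohol F9 by attack of the phenoxide through C3. F9 loses water to the same ortho-quinone methide 6, which closes to 7.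

**Further compounds**

F1 | step 7 | N'-[(E)-(5-methoxy-2,2-dimethyl-2H-chromen-6-yl)methylidene]-4-methylbenzenesulfonohydrazide | COc1c(/C=N/NS(=O)(=O)c2ccc(C)cc2)ccc2OC(C)(C)C=Cc12
F2 | step 7 | 6-(diazomethyl)-5-methoxy-2,2-dimethyl-2H-chromene | COc1c(C=[N+]=[N-])ccc2OC(C)(C)C=Cc12
F3 | step 7 | 4-methoxy-2-(methoxymethoxy)benzaldehyde | COCOc1cc(OC)ccc1C=O
F4 | step 7 | 2-(5-methoxy-2,2-dimethyl-2H-chromen-6-yl)-1-[4-methoxy-2-(methoxymethoxy)phenyl]ethanone | COCOc1cc(OC)ccc1C(=O)Cc1ccc2OC(C)(C)C=Cc2c1OC
F5 | step 7 | 1-(2-hydroxy-4-methoxyphenyl)-2-(5-methoxy-2,2-dimethyl-2H-chromen-6-yl)ethanone | COc1ccc(C(=O)Cc2ccc3OC(C)(C)C=Cc3c2OC)c(O)c1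
F6 | step 7 | (2E)-3-(dimethylamino)-1-(2-hydroxy-4-methoxyphenyl)-2-(5-methoxy-2,2-dimethyl-2H-chromen-6-yl)prop-2-en-1-one | COc1ccc(C(=O)/C(=C/N(C)C)c2ccc3OC(C)(C)C=Cc3c2OC)c(O)c1
F7 | step 6 | ({1-[4-methoxy-2-(methoxymethoxy)phenyl]ethenyl}oxy)(trimethyl)silane | COCOc1cc(OC)ccc1C(=C)O[Si](C)(C)C
F8 | step 6 | 2-bromo-1-[4-methoxy-2-(methoxymethoxy)phenyl]ethanone | COCOc1cc(OC)ccc1C(=O)CBr
F9 | step 2 | 2,4-dihydroxy-3-(1-hydroxy-3-methylbut-2-en-1-yl)benzaldehyde (racemic) | O=Cc1ccc(O)c(C(O)C=C(C)C)c1O
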